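**Plan**

- Feature: each CH2–O–C(=O)CH3 arm is what Baeyer–Villiger oxidation makes from CH2–C(=O)CH3, and each ArCH2 is a reduced ArC=O. Butane C1–C4 are therefore ring carbons 3–6 of a 1,2-dimethylcyclohexene, whose C1, C2 and methyls become the two acetyl groups, with an aroyl group on ring C4 and on ring C5.
- Retrosynthesis: benzylic C–H back to C–OAc and C=O; both CH2–O bonds (retro-Baeyer–Villiger); the two ketone carbons rejoined as the ring C=C (retro-ozonolysis); then butane C1–C2 and C3–C4 cut by retro-[4+2] into 2,3-dimethylbutadiene and an (E)-1,4-diarylbut-2-ene-1,4-dione; its C=C cut into an arylglyoxal and an aroylmethylene phosphorane.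
- Forward: two acetophenones give glyoxal and ylide, then the E-enedione; the Diels–Alder reaction closes the only ring; ketone reduction and acetylation; ozonolysis opens the ring; double Baeyer–Villiger; one hydrogenolysis removes both benzylic acetates and the O-benzyl group.
- Stereochemistry: both stereocentres arise in the cycloaddition, trans from the E-alkene and absolute sense from a chiral oxazaborolidinium Lewis acid. Later steps break no bond at these carbons, so (4S,5S) in the adduct becomes (2R,3R) in the target (the letter changes only through CIP priorities).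

Key step: step 6

Remark: the two benzylic carbinol carbons made in the ketone reduction are carried as an epimer mixture (drawn without configuration) because both become CH2 in the last step. The facial sense in the cycloaddition is assigned from the accepted binding model of this catalyst class; should the opposite sense be found, the catalyst from (R)-diphenylprolinol would be used.

**Step 1**
Reactants: 1 3,4-dimethoxyacetophenone
Product: 2 (3,4-dimethoxyphenyl)glyoxal monohydrate
Conditions: SeO2, 1,4-dioxane/H2O, 100 °C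
Reagents that add atoms: selenium dioxide O=[Se]=O; water O
Why: Riley oxidation, in which SeO2 oxidises the enolisable methyl group of an aryl methyl ketone to the aldehyde level and the glyoxal is collected as its stable crystalline hydrate.

**Step 2**
Reactants: 3 acetosyringone
Product: 4 1-[4-(benzyloxy)-3,5-dimethoxyphenyl]ethanone
Conditions: BnBr, K2CO3, acetone, 56 °C
Reagents that add atoms: benzyl bromide BrCc1ccccc1
Why: Williamson ether synthesis on the acidic para-acyl phenol, the benzyl group being chosen because it should survive Lewis acid, hydride, ozone and peracid and leave in the final hydrogenolysis.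

**Step 3**
Reactants: 4 1-[4-(benzyloxy)-3,5-dimethoxyphenyl]ethanone
Product: 5 1-[4-(benzyloxy)-3,5-dimethoxyphenyl]-2-bromoethanone
Conditions: CuBr2, EtOAc/CHCl3 (1:1), 75 °C
Reagents that add atoms: CuBr2 Br[Cu]Br
Why: α-bromination of an aryl methyl ketone through its enol with CuBr2, which brominates the side chain in preference to the acyl-deactivated ring.

**Step 4**
Reactants: 5 1-[4-(benzyloxy)-3,5-dimethoxyphenyl]-2-bromoethanone
Product: 7 1-[4-(benzyloxy)-3,5-dimethoxyphenyl]-2-(triphenylphosphoranylidene)ethanone, via phosphonium bromide 6 (not isolated)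
Conditions: PPh3, CH2Cl2, 23 °C; then 2 M aq NaOH, 23 °C
Reagents that add atoms: triphenylphosphine c1ccc(cc1)P(c1ccccc1)c1ccccc1
Why: SN2 quaternisation of PPh3 by the phenacyl bromide followed by deprotonation of the carbonyl-acidified CH2 gives the water-stable acyl-stabilised ylide.

**Step 5**
Reactants: 2 (3,4-dimethoxyphenyl)glyoxal monohydrate; 7 1-[4-(benzyloxy)-3,5-dimethoxyphenyl]-2-(triphenylphosphoranylidene)ethanone
Product: 8 (E)-1-[4-(benzyloxy)-3,5-dimethoxyphenyl]-4-(3,4-dimethoxyphenyl)but-2-ene-1,4-dione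
Conditions: CH2Cl2, 23 °C, dark
Reagents that add atoms: none
Why: Wittig olefination, in which the stabilised ylide attacks only the aldehyde carbon of the glyoxal (released from its hydrate in equilibrium) and reversible oxaphosphetane formation should lead to the E-alkene.

**Step 6**
Reactants: 8 (E)-1-[4-(benzyloxy)-3,5-dimethoxyphenyl]-4-(3,4-dimethoxyphenyl)but-2-ene-1,4-dione; 9 2,3-dimethylbuta-1,3-diene
Product: 10 (4S,5S)-4-(3,4-dimethoxybenzoyl)-5-[4-(benzyloxy)-3,5-dimethoxybenzoyl]-1,2-dimethylcyclohexene
Conditions: (S)-o-tolyl-oxazaborolidine [(3aS)-3,3-diphenyl-1-(2-methylphenyl)tetrahydropyrrolo[1,2-c][1,3,2]oxazaborole, from (S)-diphenylprolinol] (20 mol%), Tf2NH (18 mol%), 9 (5 equiv), CH2Cl2, −20 °C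
Reagents that add atoms: none
Why: Proposed new method: the N-protonated oxazaborolidine is a strong chiral Lewis acid that binds one aroyl oxygen of 8 (lone pair syn to the vinyl group, α-C–H against the ring oxygen, alkene stacked on the neighbouring phenyl) and lowers the LUMO for a concerted, suprafacial, normal-demand [4+2] cycloaddition with 9; the closest known reactions are the thermal Diels–Alder addition of trans-1,2-dibenzoylethylene to 2,3-dimethylbutadiene and cationic oxazaborolidine-catalysed Diels–Alder reactions of fumarates, acrylates and enones, while an enantioselective version on a 1,2-diaroylethylene is not established. The cyclohexene ring closes in one intermolecular cycloaddition event in which both new σ bonds (butane C1–C2 and C3–C4) form together across the alkene. The trans relation of the new stereocentres C4 and C5 follows stereospecifically from the E geometry of 8, and their absolute configuration is set by the catalyst, whose phenyl group screens one face so that the diene should add to the Si,Si face and give (4S,5S). Only enantioface selectivity is needed: 9 is symmetrical and unsubstituted at its termini, so no regio- or endo/exo question arises, and because 8 is pseudo-C2-symmetric, binding at either carbonyl exposes the same alkene face. The electron-rich aryl groups make 8 a slow thermal dienophile at −20 °C, which should suppress the racemic background reaction.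

**Step 7**
Reactants: 10 (4S,5S)-4-(3,4-dimethoxybenzoyl)-5-[4-(benzyloxy)-3,5-dimethoxybenzoyl]-1,2-dimethylcyclohexene
Product: 11 (4S,5S)-4-[hydroxy(3,4-dimethoxyphenyl)methyl]-5-{hydroxy[4-(benzyloxy)-3,5-dimethoxyphenyl]methyl}-1,2-dimethylcyclohexene (carbinol epimers)
Conditions: NaBH4, THF/MeOH (1:1), 0 → 23 °C
Reagents that add atoms: none
Why: Hydride 1,2-reduction of both aryl ketones, the two new carbinol centres forming under substrate (Felkin-type) control as an epimer mixture that is immaterial because both become CH2 in step 11, while the trans ring centres are the thermodynamic arrangement and should not erode.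

**Step 8**
Reactants: 11 (4S,5S)-4-[hydroxy(3,4-dimethoxyphenyl)methyl]-5-{hydroxy[4-(benzyloxy)-3,5-dimethoxyphenyl]methyl}-1,2-dimethylcyclohexene
Product: 12 (4S,5S)-4-[acetoxy(3,4-dimethoxyphenyl)methyl]-5-{acetoxy[4-(benzyloxy)-3,5-dimethoxyphenyl]methyl}-1,2-dimethylcyclohexene
Conditions: Ac2O, pyridine, DMAP (cat.), CH2Cl2, 0 → 23 °C
Reagents that add atoms: acetic anhydride CC(=O)OC(C)=O
Why: DMAP-catalysed O-acylation, which prevents lactol formation with the ketones released in step 9 and turns both benzylic oxygens into leaving groups for the final hydrogenolysis.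

**Step 9**
Reactants: 12 (4S,5S)-4-[acetoxy(3,4-dimethoxyphenyl)methyl]-5-{acetoxy[4-(benzyloxy)-3,5-dimethoxyphenyl]methyl}-1,2-dimethylcyclohexene
Product: 14 (4S,5S)-4-[acetoxy(3,4-dimethoxyphenyl)methyl]-5-{acetoxy[4-(benzyloxy)-3,5-dimethoxyphenyl]methyl}octane-2,7-dione, via ozonide 13 (not isolated)
Conditions: O3, CH2Cl2, −78 °C (Sudan Red 7B end-point); then PPh3, −78 → 23 °C
Reagents that add atoms: ozone [O-][O+]=O
Why: Ozonolysis (Criegee mechanism), in which the electron-rich tetrasubstituted alkene should react far faster than the alkoxyarenes when a dye marks the end-point, and PPh3 reduces the peroxidic intermediate to the two methyl ketones.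

**Step 10**
Reactants: 14 (4S,5S)-4-[acetoxy(3,4-dimethoxyphenyl)methyl]-5-{acetoxy[4-(benzyloxy)-3,5-dimethoxyphenyl]methyl}octane-2,7-dione
Product: 15 (2R,3R)-2-[acetoxy(3,4-dimethoxyphenyl)methyl]-3-{acetoxy[4-(benzyloxy)-3,5-dimethoxyphenyl]methyl}butane-1,4-diyl diacetate
Conditions: mCPBA (6 equiv), NaHCO3, CH2Cl2, 40 °C, dark
Reagents that add atoms: mCPBA OOC(=O)c1cccc(Cl)c1
Why: Double Baeyer–Villiger oxidation, in which the primary alkyl group migrates in preference to methyl in each Criegee intermediate to give the CH2–OAc arms, buffered mCPBA being chosen because it tolerates alkoxyarenes and benzylic acetates.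

**Step 11**
Reactants: 15 (2R,3R)-2-[acetoxy(3,4-dimethoxyphenyl)methyl]-3-{acetoxy[4-(benzyloxy)-3,5-dimethoxyphenyl]methyl}butane-1,4-diyl diacetate
Product: 16 Justin C, (2R,3R)-2-(3,4-dimethoxybenzyl)-3-(4-hydroxy-3,5-dimethoxybenzyl)butane-1,4-diyl diacetate
Conditions: H2 (3 atm), 10% Pd/C, EtOAc/AcOH (10:1), 23 → 40 °C
Reagents that add atoms: none
Why: Catalytic hydrogenolysis on Pd/C should cleave both electron-rich benzylic C–OAc bonds and the O-benzyl ether in one operation, leaving the primary acetates and the two homobenzylic stereocentres untouched.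

**Compound list**

1 | 3,4-dimethoxyacetophenone | CC(=O)c1ccc(OC)c(OC)c1 | starting material
2 | (3,4-dimethoxyphenyl)glyoxal monohydrate, 1-(3,4-dimethoxyphenyl)-2,2-dihydroxyethanone | OC(O)C(=O)c1ccc(OC)c(OC)c1 | intermediate
3 | acetosyringone, 1-(4-hydroxy-3,5-dimethoxyphenyl)ethanone | CC(=O)c1cc(OC)c(O)c(OC)c1 | starting material
4 | 1-[4-(benzyloxy)-3,5-dimethoxyphenyl]ethanone | CC(=O)c1cc(OC)c(OCc2ccccc2)c(OC)c1 | intermediate
5 | 1-[4-(benzyloxy)-3,5-dimethoxyphenyl]-2-bromoethanone | O=C(CBr)c1cc(OC)c(OCc2ccccc2)c(OC)c1 | intermediate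
6 | {2-[4-(benzyloxy)-3,5-dimethoxyphenyl]-2-oxoethyl}triphenylphosphonium bromide | [Br-].O=C(C[P+](c1ccccc1)(c1ccccc1)c1ccccc1)c1cc(OC)c(OCc2ccccc2)c(OC)c1 | intermediate
7 | 1-[4-(benzyloxy)-3,5-dimethoxyphenyl]-2-(triphenylphosphoranylidene)ethanone | O=C(C=P(c1ccccc1)(c1ccccc1)c1ccccc1)c1cc(OC)c(OCc2ccccc2)c(OC)c1 | intermediate
8 | (E)-1-[4-(benzyloxy)-3,5-dimethoxyphenyl]-4-(3,4-dimethoxyphenyl)but-2-ene-1,4-dione | COc1ccc(C(=O)/C=C/C(=O)c2cc(OC)c(OCc3ccccc3)c(OC)c2)cc1OC | intermediate
9 | 2,3-dimethylbuta-1,3-diene | C=C(C)C(C)=C | starting material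
10 | (4S,5S)-4-(3,4-dimethoxybenzoyl)-5-[4-(benzyloxy)-3,5-dimethoxybenzoyl]-1,2-dimethylcyclohexene (trans) | COc1ccc(C(=O)[C@H]2CC(C)=C(C)C[C@@H]2C(=O)c3cc(OC)c(OCc4ccccc4)c(OC)c3)cc1OC | intermediate
11 | (4S,5S)-4-[hydroxy(3,4-dimethoxyphenyl)methyl]-5-{hydroxy[4-(benzyloxy)-3,5-dimethoxyphenyl]methyl}-1,2-dimethylcyclohexene, both carbinol carbons as epimer mixture | COc1ccc(C(O)[C@H]2CC(C)=C(C)C[C@@H]2C(O)c3cc(OC)c(OCc4ccccc4)c(OC)c3)cc1OC | intermediate
12 | (4S,5S)-4-[acetoxy(3,4-dimethoxyphenyl)methyl]-5-{acetoxy[4-(benzyloxy)-3,5-dimethoxyphenyl]methyl}-1,2-dimethylcyclohexene, benzylic carbons as epimer mixture | COc1ccc(C(OC(C)=O)[C@H]2CC(C)=C(C)C[C@@H]2C(OC(C)=O)c3cc(OC)c(OCc4ccccc4)c(OC)c3)cc1OC | intermediate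
13 | ozonide of 12: 1,6-dimethyl-7,8,9-trioxabicyclo[4.2.1]nonane carrying the two acetoxy(aryl)methyl groups on C3 and C4, ring CH configurations as in 12 | COc1ccc(C(OC(C)=O)[C@H]2CC3(C)OOC(C)(O3)C[C@@H]2C(OC(C)=O)c4cc(OC)c(OCc5ccccc5)c(OC)c4)cc1OC | intermediate
14 | (4S,5S)-4-[acetoxy(3,4-dimethoxyphenyl)methyl]-5-{acetoxy[4-(benzyloxy)-3,5-dimethoxyphenyl]methyl}octane-2,7-dione, benzylic carbons as epimer mixture | COc1ccc(C(OC(C)=O)[C@@H](CC(C)=O)[C@H](CC(C)=O)C(OC(C)=O)c2cc(OC)c(OCc3ccccc3)c(OC)c2)cc1OC | intermediate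
15 | (2R,3R)-2-[acetoxy(3,4-dimethoxyphenyl)methyl]-3-{acetoxy[4-(benzyloxy)-3,5-dimethoxyphenyl]methyl}butane-1,4-diyl diacetate, benzylic carbons as epimer mixture | COc1ccc(C(OC(C)=O)[C@@H](COC(C)=O)[C@H](COC(C)=O)C(OC(C)=O)c2cc(OC)c(OCc3ccccc3)c(OC)c2)cc1OC | intermediate
16 | Justin C, (2R,3R)-2-(3,4-dimethoxybenzyl)-3-(4-hydroxy-3,5-dimethoxybenzyl)butane-1,4-diyl diacetate | COc1ccc(C[C@@H](COC(C)=O)[C@H](COC(C)=O)Cc2cc(OC)c(O)c(OC)c2)cc1OC | target

**Step count**

Total: 11 steps. Longest linear sequence: 10 steps (from 3 through steps 2–11); the branch from 1 joins at step 5.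

**Steps most likely to fail**

1. Step 6 (Proposed new method). The catalyst may discriminate the two alkene faces poorly, or the many ether oxygens may compete for boron and slow turnover until the uncatalysed racemic pathway takes over. Fallback from 8 and 9, returning at 10: the cycloaddition is run thermally (toluene, 110 °C, sealed tube), as is known for trans-1,2-diaroylethylenes with this diene, to give the racemic trans-diketone F1. The enantiomers are then separated by preparative chromatography on an amylose tris(3,5-dimethylphenylcarbamate) stationary phase, and the (4S,5S) enantiomer is 10.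

2. Step 10. Oxygen insertion at methyl primary-alkyl ketones is slow with mCPBA, so peracid attack on the electron-rich aryl rings or ionisation of the benzylic acetates may compete. Fallback from 14, returning at 15: TMSCl, NaI and Et3N in MeCN should give, on the more substituted side, the bis(trimethylsilyl enol ether) F2. Ozone (CH2Cl2/MeOH, −78 °C) cleaves both enol ether double bonds to the dialdehyde F3, which is reduced in the same flask with NaBH4 to the diol F4. Ac2O, pyridine and DMAP then give 15; any acetyl migration in F4 is harmless because every hydroxyl ends as an acetate.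

3. Step 11. The two hindered secondary benzylic C–O bonds may cleave incompletely on the metal surface, or acid-promoted elimination toward styrenes may erase the adjacent stereocentres. Fallback from 15, returning at 16: ionic hydrogenation with Et3SiH and BF3·OEt2 (CH2Cl2, −78 → 0 °C) removes both para-alkoxy-benzylic acetates through hydride capture of the benzylic cations, giving the O-benzyl ether of Justin C F5. Mild hydrogenolysis (H2, 1 atm, Pd/C, EtOAc, 23 °C) then removes only the benzyl group to give 16.

**Further compounds**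

F1 | step 6 | racemic trans-4-(3,4-dimethoxybenzoyl)-5-[4-(benzyloxy)-3,5-dimethoxybenzoyl]-1,2-dimethylcyclohexene (1:1 mixture of 10 and its (4R,5R) enantiomer) | COc1ccc(C(=O)[C@H]2CC(C)=C(C)C[C@@H]2C(=O)c3cc(OC)c(OCc4ccccc4)c(OC)c3)cc1OC.COc1ccc(C(=O)[C@@H]2CC(C)=C(C)C[C@H]2C(=O)c3cc(OC)c(OCc4ccccc4)c(OC)c3)cc1OC
F2 | step 10 | (2Z,6Z)-4-[acetoxy(3,4-dimethoxyphenyl)methyl]-5-{acetoxy[4-(benzyloxy)-3,5-dimethoxyphenyl]methyl}-2,7-bis(trimethylsilyloxy)octa-2,6-diene, backbone methines as in 14 | COc1ccc(C(OC(C)=O)[C@@H](/C=C(/C)O[Si](C)(C)C)[C@H](/C=C(/C)O[Si](C)(C)C)C(OC(C)=O)c2cc(OC)c(OCc3ccccc3)c(OC)c2)cc1OC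
F3 | step 10 | 2-[acetoxy(3,4-dimethoxyphenyl)methyl]-3-{acetoxy[4-(benzyloxy)-3,5-dimethoxyphenyl]methyl}butanedial, backbone methines as in 14 | COc1ccc(C(OC(C)=O)[C@@H](C=O)[C@H](C=O)C(OC(C)=O)c2cc(OC)c(OCc3ccccc3)c(OC)c2)cc1OC
F4 | step 10 | 2-[acetoxy(3,4-dimethoxyphenyl)methyl]-3-{acetoxy[4-(benzyloxy)-3,5-dimethoxyphenyl]methyl}butane-1,4-diol, backbone methines as in 15 | COc1ccc(C(OC(C)=O)[C@@H](CO)[C@H](CO)C(OC(C)=O)c2cc(OC)c(OCc3ccccc3)c(OC)c2)cc1OC
F5 | step 11 | (2R,3R)-2-[4-(benzyloxy)-3,5-dimethoxybenzyl]-3-(3,4-dimethoxybenzyl)butane-1,4-diyl diacetate | COc1ccc(C[C@@H](COC(C)=O)[C@H](COC(C)=O)Cc2cc(OC)c(OCc3ccccc3)c(OC)c2)cc1OC
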